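I read this flask at the moment when 10 % of the substrate had been converted, so I first needed that moment and then the state of the catalyst at it.

substrate 2.0 mM; precatalyst 0.20 µM

    precatalyst → enzyme (k1 = 0.0598 s⁻¹)
    substrate + enzyme → target + enzyme, rate k2*[substrate]*[enzyme]/(1 + ([substrate]/Km2) + ([target]/Kp2)) (Km2 = 3.45 mM, Kp2 = 0.0584 mM, k2 = 1.10 × 10⁸ L mol⁻¹ s⁻¹)
    substrate → uncatalysed product (k3 = 0.443 s⁻¹)

- the form that holds most of the catalyst when 10 % of the substrate are converted (precatalyst / enzyme)
- its share of the catalyst then
- factor on the rate of making target when 10 % of the substrate are converted if precatalyst is charged twice over
- factor on the rate when 10 % of the substrate are converted if precatalyst is charged at 0.020 µM instead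

Activation, the step from precatalyst to enzyme, is first order and has no other partner, so its rate integrates in closed form: the enzyme's share of the catalyst is one minus the exponential of minus its rate constant times the time. For the time of reading, I took the first-order loss of substrate to uncatalysed product, which gave 0.238 s. Enzyme starts at zero and the catalysed route adds to this loss, so I held that time as an upper limit.

I then drew the enzyme curve. It leaves zero with slope 0.0598 s⁻¹, bends at 16.7 s, and runs towards the full charge. At my time of reading it stood at 1.41 %, the activated share at the reading. It crosses the falling precatalyst curve at 11.6 s, far later than the reading, so I committed to precatalyst as the main form, with 98.6 %.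

For the two factors I went no further than this: at about equal activated shares, enzyme follows the charge, which gives twice the rate and 0.100 of it before the target term in the rate law acts. I did not carry that term through by hand.

The forecast named precatalyst at 98.8 %, beside my 98.6 %, with factors 1.6 and 0.145, calling the time of reading “far shorter than the roughly 17 s activation time”.

The simulation gave precatalyst at 98.8 %, with factors 1.61 and 0.144. In the flask charged with 0.20 µM precatalyst, the reading came at 0.204 s, earlier than my upper limit and well before the crossing, and the activated share at that time works out at 1.21 %, with 1.21 % of the catalyst standing as enzyme. In the flask charged with 0.020 µM precatalyst, my activated share of 1.41 % stands beside an enzyme share of 1.38 %.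

All constants are assumed, and the outcome is calculated.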